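## Retrosynthetic overview

1. Target 20 ← 19 by one acidic unmasking (cyclic orthoacetate → 8-OAc/7-OH, both silyl ethers off); the C5 chlorine comes from late NCS chlorination of dienol ether 18.
2. Carbocycle and pyran ring are formed together in one intramolecular inverse-demand oxa-Diels–Alder reaction of a 1,3-diacylallene (heterodiene O2=C3–C4=C4a, dienophile C8a=C1); this sets C8a from C7/C8.
3. The allene ← skipped ynedione ← double oxidation of the adduct of enyne 6 (acetylide) and enal 14.
4. Enyne 6 ← 2-C-methyl-D-ribono-1,4-lactone (supplies C7 and C8) by zinc fragmentation/propargylation.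
5. Enal 14 ← L-isoleucine (supplies C5'; C4' after inversion; C3' by chelation-controlled vinyl addition), then cross-metathesis.

Assumption: 2-C-methyl-D-ribono-1,4-lactone (the saccharinic lactone made in one operation from D-fructose and lime) is taken as a purchasable chiral-pool compound.

Atom labels follow the target: O2, C1, C3, C4, C4a, C5–C8, C8a in the bicycle and C1'–C7' in the side chain.

## Route

Step 1
Reactants: 1 2-C-methyl-D-ribono-1,4-lactone
Product: 2 5-deoxy-5-iodo-2-C-methyl-D-ribono-1,4-lactone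
Conditions: PPh3, I2, imidazole, THF, rt → 50 °C
Reagents that add atoms: iodine, [I][I]
Why: Appel-type (Garegg–Samuelsson) iodination is selective for the primary hydroxyl; no stereocentre is touched.

Step 2
Reactants: 2 5-deoxy-5-iodo-2-C-methyl-D-ribono-1,4-lactone
Product: 3 5-deoxy-5-iodo-2,3-O-(1-methoxyethylidene)-2-C-methyl-D-ribono-1,4-lactone
Conditions: MeC(OMe)3, PPTS (cat.), CH2Cl2, rt; Et3N quench
Reagents that add atoms: trimethyl orthoacetate, CC(OC)(OC)OC
Why: Acid-catalysed transorthoesterification onto the cis-2,3-diol gives the cyclic orthoacetate, which masks the diol and already carries the future acetyl group; the new orthoester centre is an inconsequential mixture removed in step 14.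

Step 3
Reactants: 3 iodo orthoester lactone
Product: 4 5-deoxy-5-iodo-2,3-O-(1-methoxyethylidene)-2-C-methyl-D-ribofuranose
Conditions: iBu2AlH (1.2 equiv), CH2Cl2, −78 °C; Rochelle salt work-up
Reagents that add atoms: none
Why: Low-temperature hydride reduction of the lactone stops at the lactol because the tetrahedral aluminate is stable at −78 °C; orthoester and iodide are inert.

Step 4
Reactants: 4 iodo lactol
Product: 6 1-[(4S,5R)-5-ethenyl-2-methoxy-2,4-dimethyl-1,3-dioxolan-4-yl]but-3-yn-1-ol, via pentenal 5 (not isolated)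
Conditions: Zn dust (10 equiv), HC≡CCH2Br (3 equiv), THF/H2O (4:1), sonication, 40 °C
Reagents that add atoms: propargyl bromide, C#CCBr
Why: Bernet–Vasella-type reductive fragmentation (zinc insertion into C–I, β-alkoxide elimination) opens the furanose to the pent-4-enal, which is trapped by Barbier propargylation in the same near-neutral medium; the new carbinol centre is oxidised later and C7/C8 are untouched.

Step 5
Reactants: 7 L-isoleucine
Product: 8 (2S,3S)-2-hydroxy-3-methylpentanoic acid
Conditions: NaNO2, 0.5 M H2SO4, 0 °C → rt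
Reagents that add atoms: water, O
Why: Diazotisation of the α-amino acid gives the α-hydroxy acid with retention (double inversion through the α-lactone).

Step 6
Reactants: 8 (2S,3S)-2-hydroxy-3-methylpentanoic acid
Product: 9 (3S,4S)-3-hydroxy-4-methylhexan-2-one
Conditions: MeLi (3.5 equiv), Et2O/THF, 0 °C → rt; inverse quench into cold 1 M HCl
Reagents that add atoms: methyllithium, [Li]C
Why: Methyllithium adds to the lithium carboxylate to a stable gem-diolate (carboxylic acid to methyl ketone), which releases the ketone only on quench; no stereocentre is touched.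

Step 7
Reactants: 9 (3S,4S)-3-hydroxy-4-methylhexan-2-one
Product: 11 (3R,4S)-3-hydroxy-4-methylhexan-2-one, via formate ester 10 (not isolated)
Conditions: PPh3, DIAD, HCO2H, THF, 0 °C → rt; then NaHCO3 (cat.), MeOH, rt
Reagents that add atoms: formic acid, O=CO
Why: Mitsunobu reaction: formate displaces the oxyphosphonium by SN2 at the carbonyl-activated carbinol carbon and inverts C3 (the future C4'); the formate is then removed by mild methanolysis.

Step 8
Reactants: 11 (3R,4S)-3-hydroxy-4-methylhexan-2-one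
Product: 12 (3R,4R,5S)-3,5-dimethylhept-1-ene-3,4-diol
Conditions: CH2=CHMgBr (3 equiv), THF, −78 → 0 °C; aq. NH4Cl
Reagents that add atoms: vinylmagnesium bromide, C=C[Mg]Br
Why: Chelation-controlled Grignard addition (Cram cyclic model): the magnesium alkoxide and the ketone oxygen form a five-membered chelate and vinyl attacks the face opposite the sec-butyl group, giving the syn (3R) tertiary carbinol, the future C3'.

Step 9
Reactants: 12 (3R,4R,5S)-3,5-dimethylhept-1-ene-3,4-diol
Product: 13 (2E,4R,5R,6S)-4,5-dihydroxy-4,6-dimethyloct-2-enal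
Conditions: crotonaldehyde (5 equiv), second-generation Hoveyda–Grubbs catalyst [RuCl2(H2IMes)(=CH-C6H4-2-OiPr)] (5 mol %), CH2Cl2, 40 °C
Reagents that add atoms: (E)-crotonaldehyde, C/C=C/C=O
Why: Olefin cross-metathesis of a free tertiary allylic alcohol (which does not homodimerise) with an enal partner gives the E-enal under thermodynamic control.

Step 10
Reactants: 13 dihydroxy enal
Product: 14 (2E,4R,5R,6S)-4,6-dimethyl-4,5-bis(triethylsilyloxy)oct-2-enal
Conditions: TESOTf (3 equiv), 2,6-lutidine (5 equiv), CH2Cl2, −78 → 0 °C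
Reagents that add atoms: triethylsilyl trifluoromethanesulfonate, CC[Si](CC)(CC)OS(=O)(=O)C(F)(F)F
Why: Silyl triflate silylation protects the secondary and the tertiary hydroxyl; the enal has no γ-hydrogen and cannot be enolised.

Step 11
Reactants: 6 enyne alcohol; 14 bis-silylated enal
Product: 15 (6E,8R,9R,10S)-1-[(4S,5R)-5-ethenyl-2-methoxy-2,4-dimethyl-1,3-dioxolan-4-yl]-8,10-dimethyl-8,9-bis(triethylsilyloxy)dodec-6-en-3-yne-1,5-diol
Conditions: 6 (1.1 equiv), n-BuLi (2.2 equiv), THF, −78 °C; then 14, −78 → −40 °C; pH 7 buffer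
Reagents that add atoms: none
Why: 1,2-Addition of the lithium acetylide (alkoxide/acetylide dianion of 6) to the enal joins the two fragments; both new carbinol centres are oxidised in the next step.

Step 12
Reactants: 15 enyne diol
Product: 18 7,8-O-(1-methoxyethylidene) derivative of (7R,8R,8aS)-7,8-dihydroxy-7-methyl-3-[(1E,3R,4R,5S)-3,5-dimethyl-3,4-bis(triethylsilyloxy)hept-1-en-1-yl]-8,8a-dihydro-1H-isochromen-6(7H)-one, via ynedione 16 (not isolated), via diacylallene 17 (not isolated)
Conditions: Dess–Martin periodinane (3 equiv), pyridine, CH2Cl2, 0 °C → rt; aq. NaHCO3/Na2S2O3 work-up; then Et3N (0.1 equiv), PhMe (0.01 M), rt → 80 °C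
Reagents that add atoms: none
Why: Double oxidation gives the skipped ynedione, whose doubly activated C5 methylene lets Et3N isomerise it to the 1,3-diacylallene; this closes both rings in a Tietze-type intramolecular inverse-electron-demand oxa-Diels–Alder reaction, with C8a expected to be set by C7/C8 through the tether conformer that keeps C8–H (not C8–O) anti to the forming C4a–C8a bond and the C7 methyl away from C1, placing C1 cis to O8.

Step 13
Reactants: 18 bicyclic dienol ether ketone
Product: 19 5-chloro derivative of 18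
Conditions: NCS (1.05 equiv), MeCN, 0 °C → rt
Reagents that add atoms: N-chlorosuccinimide, O=C1CCC(=O)N1Cl
Why: Electrophilic chlorination of the push-pull dienol ether occurs at its nucleophilic terminus C5 (α to the C6 carbonyl), as in halogenation of azaphilones and steroid dienol ethers; loss of H5 restores the vinylogous ester.

Step 14
Reactants: 19 chlorinated orthoester bis-silyl ether
Product: 20 8a-epi-hypocrellone A
Conditions: HF·pyridine, pyridine, THF, H2O (5 equiv), 0 °C → rt
Reagents that add atoms: water, O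
Why: Acid-catalysed orthoester hydrolysis opens the ortho acid to the secondary (axial) 8-acetate and frees the tertiary 7-OH (any 7-acetate equilibrates through the same ortho acid to the less hindered ester), while HF cleaves both Si–O bonds; no stereocentre is touched.

## Compound list

1 | 2-C-methyl-D-ribono-1,4-lactone, (3R,4R,5R)-3,4-dihydroxy-5-(hydroxymethyl)-3-methyloxolan-2-one | OC[C@H]1OC(=O)[C@](C)(O)[C@@H]1O | starting material
2 | 5-deoxy-5-iodo-2-C-methyl-D-ribono-1,4-lactone | IC[C@H]1OC(=O)[C@](C)(O)[C@@H]1O | intermediate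
3 | 5-deoxy-5-iodo-2,3-O-(1-methoxyethylidene)-2-C-methyl-D-ribono-1,4-lactone (both orthoester epimers) | IC[C@H]1OC(=O)[C@]2(C)OC(C)(OC)O[C@H]12 | intermediate
4 | 5-deoxy-5-iodo-2,3-O-(1-methoxyethylidene)-2-C-methyl-D-ribofuranose (anomers) | IC[C@H]1OC(O)[C@]2(C)OC(C)(OC)O[C@H]12 | intermediate
5 | (4R,5R)-5-ethenyl-2-methoxy-2,4-dimethyl-1,3-dioxolane-4-carbaldehyde | O=C[C@]1(C)OC(C)(OC)O[C@@H]1C=C | intermediate
6 | 1-[(4S,5R)-5-ethenyl-2-methoxy-2,4-dimethyl-1,3-dioxolan-4-yl]but-3-yn-1-ol (carbinol epimers) | C#CCC(O)[C@]1(C)OC(C)(OC)O[C@@H]1C=C | intermediate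
7 | L-isoleucine, (2S,3S)-2-amino-3-methylpentanoic acid | CC[C@H](C)[C@H](N)C(=O)O | starting material
8 | (2S,3S)-2-hydroxy-3-methylpentanoic acid | CC[C@H](C)[C@H](O)C(=O)O | intermediate
9 | (3S,4S)-3-hydroxy-4-methylhexan-2-one | CC[C@H](C)[C@H](O)C(C)=O | intermediate
10 | (3R,4S)-4-methyl-2-oxohexan-3-yl formate | CC[C@H](C)[C@@H](OC=O)C(C)=O | intermediate
11 | (3R,4S)-3-hydroxy-4-methylhexan-2-one | CC[C@H](C)[C@@H](O)C(C)=O | intermediate
12 | (3R,4R,5S)-3,5-dimethylhept-1-ene-3,4-diol | CC[C@H](C)[C@@H](O)[C@](C)(O)C=C | intermediate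
13 | (2E,4R,5R,6S)-4,5-dihydroxy-4,6-dimethyloct-2-enal | CC[C@H](C)[C@@H](O)[C@](C)(O)/C=C/C=O | intermediate
14 | (2E,4R,5R,6S)-4,6-dimethyl-4,5-bis(triethylsilyloxy)oct-2-enal | CC[C@H](C)[C@@H](O[Si](CC)(CC)CC)[C@](C)(O[Si](CC)(CC)CC)/C=C/C=O | intermediate
15 | (6E,8R,9R,10S)-1-[(4S,5R)-5-ethenyl-2-methoxy-2,4-dimethyl-1,3-dioxolan-4-yl]-8,10-dimethyl-8,9-bis(triethylsilyloxy)dodec-6-en-3-yne-1,5-diol (carbinol epimers) | CC[C@H](C)[C@@H](O[Si](CC)(CC)CC)[C@](C)(O[Si](CC)(CC)CC)/C=C/C(O)C#CCC(O)[C@]1(C)OC(C)(OC)O[C@@H]1C=C | intermediate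
16 | (6E,8R,9R,10S)-1-[(4R,5R)-5-ethenyl-2-methoxy-2,4-dimethyl-1,3-dioxolan-4-yl]-8,10-dimethyl-8,9-bis(triethylsilyloxy)dodec-6-en-3-yne-1,5-dione | CC[C@H](C)[C@@H](O[Si](CC)(CC)CC)[C@](C)(O[Si](CC)(CC)CC)/C=C/C(=O)C#CCC(=O)[C@]1(C)OC(C)(OC)O[C@@H]1C=C | intermediate
17 | (6E,8R,9R,10S)-1-[(4R,5R)-5-ethenyl-2-methoxy-2,4-dimethyl-1,3-dioxolan-4-yl]-8,10-dimethyl-8,9-bis(triethylsilyloxy)dodeca-2,3,6-triene-1,5-dione (both allene axes) | CC[C@H](C)[C@@H](O[Si](CC)(CC)CC)[C@](C)(O[Si](CC)(CC)CC)/C=C/C(=O)C=C=CC(=O)[C@]1(C)OC(C)(OC)O[C@@H]1C=C | intermediate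
18 | 7,8-O-(1-methoxyethylidene) derivative of (7R,8R,8aS)-7,8-dihydroxy-7-methyl-3-[(1E,3R,4R,5S)-3,5-dimethyl-3,4-bis(triethylsilyloxy)hept-1-en-1-yl]-8,8a-dihydro-1H-isochromen-6(7H)-one | CC[C@H](C)[C@@H](O[Si](CC)(CC)CC)[C@](C)(O[Si](CC)(CC)CC)/C=C/C1=CC2=CC(=O)[C@]3(C)OC(C)(OC)O[C@@H]3[C@@H]2CO1 | intermediate
19 | 5-chloro derivative of 18, (7R,8R,8aS) | CC[C@H](C)[C@@H](O[Si](CC)(CC)CC)[C@](C)(O[Si](CC)(CC)CC)/C=C/C1=CC2=C(Cl)C(=O)[C@]3(C)OC(C)(OC)O[C@@H]3[C@@H]2CO1 | intermediate
20 | 8a-epi-hypocrellone A, (7R,8R,8aS)-5-chloro-3-[(1E,3R,4R,5S)-3,4-dihydroxy-3,5-dimethylhept-1-en-1-yl]-7-hydroxy-7-methyl-6-oxo-6,7,8,8a-tetrahydro-1H-isochromen-8-yl acetate | CC[C@H](C)[C@@H](O)[C@](C)(O)/C=C/C1=CC2=C(Cl)C(=O)[C@](C)(O)[C@H](OC(C)=O)[C@@H]2CO1 | target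

## Step count and risk

Total steps: 14. Longest linear sequence: 10 steps (7 → 20, steps 5–10 then 11–14); the sugar branch is 8 steps (1 → 20).

The three steps most likely to fail:

Step 12 (oxidation/isomerisation/cycloaddition cascade). The electrophilic diacylallene 17 may oligomerise before it cyclises, the terminal alkene is the polarity-mismatched partner, and the C8a selectivity is a prediction from the tether model, not a certainty.

Step 7 (Mitsunobu inversion of a β-branched α-ketol). Elimination or partial epimerisation could compete. The fallback sets out from 8 and comes back at 11, moving the inversion to the acid oxidation level, where SN2 at an α-sulfonyloxy amide is clean. Acid 8 is coupled with MeNHOMe·HCl (EDC, HOBt) to the Weinreb amide F1. Tf2O/2,6-lutidine gives the triflate F2. CsOAc in DMF displaces it with inversion to the acetate F3. Excess MeMgBr converts the amide into the methyl ketone and strips the acetate, giving 11.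

Step 14 (one-pot orthoester opening and desilylation). The orthoester could open to the tertiary 7-acetate, and the product is acid-sensitive. The fallback sets out from 19 and comes back at 20, installing the acetate by direct acylation. PPTS (cat.) in dry MeOH at 0 °C transfers the orthoester to methanol and frees the 7,8-diol F4 with both silyl ethers intact. Ac2O/pyridine acetylates only the secondary C8 hydroxyl (C7–OH is tertiary, the side-chain oxygens are silylated) to give the acetate F5. HF·pyridine removes the two silyl groups to give 20.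

## Further compounds

F1 | step 7 | (2S,3S)-2-hydroxy-N-methoxy-N,3-dimethylpentanamide | CC[C@H](C)[C@H](O)C(=O)N(C)OC
F2 | step 7 | (2S,3S)-1-[methoxy(methyl)amino]-3-methyl-1-oxopentan-2-yl trifluoromethanesulfonate | CC[C@H](C)[C@H](OS(=O)(=O)C(F)(F)F)C(=O)N(C)OC
F3 | step 7 | (2R,3S)-1-[methoxy(methyl)amino]-3-methyl-1-oxopentan-2-yl acetate | CC[C@H](C)[C@@H](OC(C)=O)C(=O)N(C)OC
F4 | step 14 | (7R,8R,8aS)-5-chloro-7,8-dihydroxy-7-methyl-3-[(1E,3R,4R,5S)-3,5-dimethyl-3,4-bis(triethylsilyloxy)hept-1-en-1-yl]-8,8a-dihydro-1H-isochromen-6(7H)-one | CC[C@H](C)[C@@H](O[Si](CC)(CC)CC)[C@](C)(O[Si](CC)(CC)CC)/C=C/C1=CC2=C(Cl)C(=O)[C@](C)(O)[C@H](O)[C@@H]2CO1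
F5 | step 14 | 3',4'-bis(triethylsilyl) ether of 20 | CC[C@H](C)[C@@H](O[Si](CC)(CC)CC)[C@](C)(O[Si](CC)(CC)CC)/C=C/C1=CC2=C(Cl)C(=O)[C@](C)(O)[C@H](OC(C)=O)[C@@H]2CO1
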